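**Retrosynthetic overview**

- Acetates last: 12-OAc by selective acylation of a 12,13-diol; 8-OAc and 20-OAc are put on while that diol is masked as a cyclic boronate.
- C13–C14 bond and the C13 stereocentre: chelation-controlled vinylmagnesium addition to a 12β-hydroxy 13-ketone.
- C12–O and the C12 stereocentre: bromohydrin → epoxide → hydrolysis on a tricyclic enol ether (temporary ring C, O8–C13), itself made from a lactol by Wittig olefination (C12=C13).
- C20–O (key bond): anodic, palladium-catalysed δ-methyl C–H lactonisation of an 8-acetoxy C12 carboxylic acid (temporary δ-lactone).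
- That acid comes from (−)-sclareol by oxidative side-chain cleavage. Rings A and B are never built (bought with C5, C8, C9, C10); the temporary rings are formed in the order δ-lactone, then dihydropyran ring C, and both are opened again.

Assumption: labdane numbering, β = the face of C20; (1-ethoxyethyl)triphenylphosphonium chloride is taken as an available reagent (one operation from PPh3 and commercial 1-chloroethyl ethyl ether).

**Route**

Step 1
Reactants: 1 (−)-sclareol
Product: 5 8α-acetoxy-13,14,15,16-tetranorlabdan-12-oic acid, via hydroxy ketone 2 (not isolated), via sclareol oxide 3 (not isolated), via acetoxy aldehyde 4 (not isolated)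
Conditions: RuCl3 (3 mol %), NaIO4 (10 equiv), EtOAc/MeCN/H2O, 40 °C
Reagents that add atoms: sodium periodate, [Na+].[O-]I(=O)(=O)=O (oxygen, relayed by RuO4); water, O
Why: RuO4 made in situ cleaves the vinyl carbinol to the methyl ketone, which cyclises to the enol ether and is cleaved again (ruthenium tetroxide oxidative cleavage), so C13/C16 end up as the 8-acetate and C12 as the acid; C5, C8, C9 and C10 come unchanged from sclareol.

Step 2
Reactants: 5 8α-acetoxy-13,14,15,16-tetranorlabdan-12-oic acid
Product: 6 8α-acetoxy-13,14,15,16-tetranorlabdan-12,20-olide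
Conditions: Pd(OAc)2 (10 mol %), N-acetylglycine (20 mol %), NaOAc (1 equiv), Bu4NPF6, HFIP/AcOH 9:1, 50 °C, undivided cell, graphite anode, platinum cathode, 2 mA, 2.5 F/mol
Reagents that add atoms: none
Why: Proposed new method: carboxylate-bound divalent palladium cleaves a C–H bond of the δ-methyl group C20 by concerted metalation–deprotonation through a seven-membered palladacycle; this is the only open path because the β-carbon C9 is a methine between two quaternary carbons and both γ-carbons (C8, C10) carry no hydrogen, while the preference of palladium for CH3 over CH2 spares C1 and C7 and the acetoxy-bearing C8 deactivates C17; anodic oxidation to tetravalent palladium then triggers C20–O reductive elimination to the δ-lactone with H2 evolved at the cathode; the closest known chemistry is palladium-catalysed β- and γ-C(sp3)–H lactonisation of free aliphatic acids with chemical oxidants and anodic palladium-catalysed C(sp3)–H acetoxylation; no stereocentre is created.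

Step 3
Reactants: 6 8α-acetoxy-13,14,15,16-tetranorlabdan-12,20-olide
Product: 7 12,20-epoxy-13,14,15,16-tetranorlabdane-8α,12-diol
Conditions: iBu2AlH (4 equiv), CH2Cl2, −78 to −45 °C; aq. potassium sodium tartrate
Reagents that add atoms: none
Why: Diisobutylaluminium hydride partial reduction stops at the aluminium hemiacetal of the δ-lactone at low temperature and strips the tertiary acetate reductively, freeing O8 for the next ring; no stereocentre of the target is touched (C12 of the lactol is an anomeric mixture).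

Step 4
Reactants: 7 12,20-epoxy-13,14,15,16-tetranorlabdane-8α,12-diol
Product: 9 8α,13-epoxy-14,15-dinorlabd-12-en-20-ol, via acyclic enol ether 8 (not isolated)
Conditions: (1-ethoxyethyl)triphenylphosphonium chloride (4 equiv), KOtBu (4 equiv), THF, 0 °C to rt; then TsOH·H2O (5 mol %), PhMe, 80 °C
Reagents that add atoms: (1-ethoxyethyl)triphenylphosphonium chloride, CCOC(C)[P+](c1ccccc1)(c1ccccc1)c1ccccc1.[Cl-] (gives C13 and C16)
Why: Wittig olefination of the open hydroxy-aldehyde form with the α-ethoxy ylide installs C13 and C16 as an enol ether, and acid-catalysed addition of the 8-OH with loss of ethanol (transketalisation–elimination, the sclareol oxide closure) gives the six-membered cyclic enol ether that later controls C12; no stereocentre is set.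

Step 5
Reactants: 9 8α,13-epoxy-14,15-dinorlabd-12-en-20-ol
Product: 12 (12R)-8α,12,20-trihydroxy-14,15-dinorlabdan-13-one, via bromohydrin 10 (not isolated), via ketal epoxide 11 (not isolated)
Conditions: NBS (1.05 equiv), THF/H2O 4:1, 0 °C; then K2CO3 (2 equiv), rt
Reagents that add atoms: water, O (both new oxygens of 12); N-bromosuccinimide, O=C1CCC(=O)N1Br (bromine, held only in 10)
Why: Bromohydrin formation, Williamson-type epoxide closure and epoxide hydrolysis: Br+ adds axially to C12 from the α-face (the β-face is screened by the axial C17 and C20 groups) with water trans at C13, the 13β-alkoxide displaces bromide with inversion to the β-epoxide, and water opens it at the ketal carbon, leaving the 12-oxygen β, i.e. 12R, under control of the ring stereocentres C8, C9 and C10.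

Step 6
Reactants: 12 (12R)-8α,12,20-trihydroxy-14,15-dinorlabdan-13-one
Product: 13 (12R,13R)-labd-14-ene-8α,12,13,20-tetraol
Conditions: CH2=CHMgBr (6 equiv), THF, −78 to 0 °C; aq. NH4Cl
Reagents that add atoms: vinylmagnesium bromide, C=C[Mg]Br
Why: Grignard addition under Cram chelation control: magnesium bridges the 12-alkoxide and the ketone oxygen (the hemiketal opens on deprotonation) and vinyl attacks C13 from the side of the small C12–H, giving 13R.

Step 7
Reactants: 13 (12R,13R)-labd-14-ene-8α,12,13,20-tetraol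
Product: 16 (12R,13R)-8α,20-diacetoxylabd-14-ene-12,13-diol, via diol boronate 14 (not isolated), via diacetate boronate 15 (not isolated)
Conditions: PhB(OH)2 (1.1 equiv), PhMe, 4 Å MS, rt; then Ac2O (6 equiv), Et3N, DMAP (1 equiv), 50 °C; then pinacol (3 equiv), rt
Reagents that add atoms: acetic anhydride, CC(=O)OC(C)=O; phenylboronic acid, OB(O)c1ccccc1 (held only in 14 and 15)
Why: The 12,13-diol is masked in situ as its five-membered phenylboronic ester, DMAP-catalysed acetylation then takes the primary 20-OH and the tertiary 8-OH, and boron–diol exchange with pinacol returns the diol; no stereocentre is affected.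

Step 8
Reactants: 16 (12R,13R)-8α,20-diacetoxylabd-14-ene-12,13-diol
Product: 17 (12R,13R)-8α,12,20-triacetoxylabd-14-en-13-ol (CNP0265137.1)
Conditions: Ac2O (1.5 equiv), pyridine, DMAP (5 mol %), CH2Cl2, 0 °C to rt
Reagents that add atoms: acetic anhydride, CC(=O)OC(C)=O
Why: Pyridine/DMAP acetylation is selective for the secondary 12-OH over the hindered tertiary allylic 13-OH, giving the target without touching any stereocentre.

**Compound list**

1 | (−)-sclareol, (13R)-labd-14-ene-8α,13-diol | C=C[C@](C)(O)CC[C@@H]1[C@@]2(C)CCCC(C)(C)[C@@H]2CC[C@@]1(C)O | starting material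
2 | 8α-hydroxy-14,15-dinorlabdan-13-one (not isolated) | CC(=O)CC[C@@H]1[C@@]2(C)CCCC(C)(C)[C@@H]2CC[C@@]1(C)O | intermediate
3 | sclareol oxide, 8α,13-epoxy-14,15-dinorlabd-12-ene (not isolated) | CC1=CC[C@@H]2[C@@]3(C)CCCC(C)(C)[C@@H]3CC[C@@]2(C)O1 | intermediate
4 | 8α-acetoxy-13,14,15,16-tetranorlabdan-12-al (not isolated) | O=CC[C@@H]1[C@@]2(C)CCCC(C)(C)[C@@H]2CC[C@@]1(C)OC(C)=O | intermediate
5 | 8α-acetoxy-13,14,15,16-tetranorlabdan-12-oic acid | OC(=O)C[C@@H]1[C@@]2(C)CCCC(C)(C)[C@@H]2CC[C@@]1(C)OC(C)=O | intermediate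
6 | 8α-acetoxy-13,14,15,16-tetranorlabdan-12,20-olide (δ-lactone: C12 carbonyl, ring oxygen on C20) | O=C1C[C@@H]2[C@@]3(CO1)CCCC(C)(C)[C@@H]3CC[C@@]2(C)OC(C)=O | intermediate
7 | 12,20-epoxy-13,14,15,16-tetranorlabdane-8α,12-diol (δ-lactol, both anomers; equilibrates through the open hydroxy aldehyde with the 8,12-lactol) | OC1C[C@@H]2[C@@]3(CO1)CCCC(C)(C)[C@@H]3CC[C@@]2(C)O | intermediate
8 | 13-ethoxy-14,15-dinorlabd-12-ene-8α,20-diol (E/Z mixture, not isolated) | CCOC(C)=CC[C@@H]1[C@@]2(CO)CCCC(C)(C)[C@@H]2CC[C@@]1(C)O | intermediate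
9 | 8α,13-epoxy-14,15-dinorlabd-12-en-20-ol (20-hydroxysclareol oxide) | CC1=CC[C@@H]2[C@@]3(CO)CCCC(C)(C)[C@@H]3CC[C@@]2(C)O1 | intermediate
10 | 12α-bromo-8α,13-epoxy-14,15-dinorlabdane-13β,20-diol (not isolated) | C[C@@]1(O)[C@@H](Br)C[C@@H]2[C@@]3(CO)CCCC(C)(C)[C@@H]3CC[C@@]2(C)O1 | intermediate
11 | 8α,13:12β,13β-diepoxy-14,15-dinorlabdan-20-ol (not isolated) | C[C@@]12O[C@@H]1C[C@@H]3[C@@]4(CO)CCCC(C)(C)[C@@H]4CC[C@@]3(C)O2 | intermediate
12 | (12R)-8α,12,20-trihydroxy-14,15-dinorlabdan-13-one (drawn open; in equilibrium with its 8,13-hemiketal) | CC(=O)[C@H](O)C[C@@H]1[C@@]2(CO)CCCC(C)(C)[C@@H]2CC[C@@]1(C)O | intermediate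
13 | (12R,13R)-labd-14-ene-8α,12,13,20-tetraol | C=C[C@@](C)(O)[C@@H](C[C@@H]1[C@@]2(CO)CCCC(C)(C)[C@@H]2CC[C@@]1(C)O)O | intermediate
14 | 12,13-O-phenylboranediyl derivative of tetraol 13 (not isolated) | C=C[C@@]1(C)OB(c2ccccc2)O[C@@H]1C[C@@H]3[C@@]4(CO)CCCC(C)(C)[C@@H]4CC[C@@]3(C)O | intermediate
15 | 8,20-di-O-acetyl-12,13-O-phenylboranediyl derivative of tetraol 13 (not isolated) | C=C[C@@]1(C)OB(c2ccccc2)O[C@@H]1C[C@@H]3[C@@]4(COC(C)=O)CCCC(C)(C)[C@@H]4CC[C@@]3(C)OC(C)=O | intermediate
16 | (12R,13R)-8α,20-diacetoxylabd-14-ene-12,13-diol | C=C[C@@](C)(O)[C@@H](C[C@@H]1[C@@]2(COC(C)=O)CCCC(C)(C)[C@@H]2CC[C@@]1(C)OC(C)=O)O | intermediate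
17 | (12R,13R)-8α,12,20-triacetoxylabd-14-en-13-ol (CNP0265137.1) | C=C[C@@](C)(O)[C@@H](C[C@@H]1[C@@]2(COC(C)=O)CCCC(C)(C)[C@@H]2CC[C@@]1(C)OC(C)=O)OC(C)=O | target

**Step count**

Total steps: 8. Longest linear sequence: 8 (the route is fully linear from 1).

**Three steps most likely to fail**

Step 2 (the proposed anodic δ-lactonisation) is the least certain. A seven-membered palladacycle has no precedent for carboxylate-directed C(sp3)–H cleavage. C17 is a second δ-methyl group, and its palladation would end in loss of the neighbouring acetate. In an ionising solvent 5 may also close to sclareolide. The fallback uses known chemistry, sets out from 5 and comes back at 7. Saponification and acid relactonisation (KOH, MeOH/H2O, reflux; then H2SO4) give (+)-sclareolide F1. Enolate oxygenation (KN(SiMe3)2, THF, −78 °C; then O2, P(OEt)3) gives 11α-hydroxysclareolide F2, the oxygen entering from the open α-face and pointing towards C1. Dess–Martin oxidation gives 11-oxosclareolide F3. NaBH4 (MeOH, −40 °C) delivers hydride from the same open face and gives 11β-hydroxysclareolide F4, whose hydroxyl is held syn to C20 by the rigid lactone. The hypoiodite reaction (PhI(OAc)2, I2, cyclohexane, hν) abstracts a C20 hydrogen through a six-membered transition state and closes 11β,20-epoxysclareolide F5. SmI2 (THF/MeOH, −78 °C) cleaves the C11–O bond next to the lactone carbonyl to give 20-hydroxysclareolide F6. iBu2AlH at −78 °C then gives the lactol, which equilibrates through the open hydroxy aldehyde to 7 and enters step 4.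

Step 5 may fail because the open α-bromo ketone tautomer of 10 can undergo Favorskii rearrangement or a ketol shift in aqueous base. The fallback sets out from 9 and comes back at 12. The NBS/water stage is run alone and bromohydrin 10 is isolated. Bromide is displaced directly by acetate (KOAc, 18-crown-6, MeCN, 40 °C; SN2 with inversion on the open-chain bromo ketone, no epoxide and no aqueous base) to give (12R)-12-acetoxy-8α,20-dihydroxy-14,15-dinorlabdan-13-one F7. Brief methanolysis (K2CO3, MeOH, 0 °C) then gives 12.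

Step 7 may fail because the tertiary 8-OH can acetylate too slowly for the transient boronate to survive. The fallback sets out from 13 and comes back at 16. 2,2-Dimethoxypropane with PPTS in CH2Cl2 gives the isolable (12R,13R)-12,13-O-isopropylidenelabd-14-ene-8α,12,13,20-tetraol F8. Acetyl chloride with N,N-dimethylaniline (CH2Cl2, 40 °C, the classical conditions for the tertiary hydroxyl of sclareol) gives its 8,20-diacetate F9. Aqueous acetic acid (80 %, 40 °C) removes the acetonide and gives 16.

Further compounds
F1 | step 2 | (+)-sclareolide | O=C1C[C@@H]2[C@@]3(C)CCCC(C)(C)[C@@H]3CC[C@@]2(C)O1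
F2 | step 2 | 11α-hydroxysclareolide (hydroxyl towards C1) | O=C1[C@@H](O)[C@@H]2[C@@]3(C)CCCC(C)(C)[C@@H]3CC[C@@]2(C)O1
F3 | step 2 | 11-oxosclareolide | O=C1C(=O)[C@@H]2[C@@]3(C)CCCC(C)(C)[C@@H]3CC[C@@]2(C)O1
F4 | step 2 | 11β-hydroxysclareolide (hydroxyl towards C20) | O=C1[C@H](O)[C@@H]2[C@@]3(C)CCCC(C)(C)[C@@H]3CC[C@@]2(C)O1
F5 | step 2 | 11β,20-epoxysclareolide | O=C1[C@H](O4)[C@@H]2[C@@]3(C4)CCCC(C)(C)[C@@H]3CC[C@@]2(C)O1
F6 | step 2 | 20-hydroxysclareolide | O=C1C[C@@H]2[C@@]3(CO)CCCC(C)(C)[C@@H]3CC[C@@]2(C)O1
F7 | step 5 | (12R)-12-acetoxy-8α,20-dihydroxy-14,15-dinorlabdan-13-one | CC(=O)[C@H](OC(C)=O)C[C@@H]1[C@@]2(CO)CCCC(C)(C)[C@@H]2CC[C@@]1(C)O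
F8 | step 7 | (12R,13R)-12,13-O-isopropylidenelabd-14-ene-8α,12,13,20-tetraol | C=C[C@@]1(C)OC(C)(C)O[C@@H]1C[C@@H]2[C@@]3(CO)CCCC(C)(C)[C@@H]3CC[C@@]2(C)O
F9 | step 7 | 8,20-di-O-acetyl derivative of the 12,13-acetonide | C=C[C@@]1(C)OC(C)(C)O[C@@H]1C[C@@H]2[C@@]3(COC(C)=O)CCCC(C)(C)[C@@H]3CC[C@@]2(C)OC(C)=O
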